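The route builds ring B (C5–C6–C7–C8–C9–C10) first as a cyclopentane and disconnects the C9–C10 bond of the diosphenol. A desymmetrising NHC benzoin of a prochiral trione-aldehyde sets quaternary C5 and gives a hydrindane α-ketol (C8=O, C10–OH). Vinyl Grignard addition and ozonolysis then attach C9 to C8 as a formyl group. In the key step this 1-hydroxycyclopentanecarbaldehyde undergoes an α-ketol 1,2-shift of C10 from C8 to C9 (ring expansion five to six) and loses the C10 hydroxyl. This delivers in one operation the contiguous C8(=O)–C9(OH)=C10 array, the feature the step exploits. C3/C4 follow from hydroboration anti to the axial C5 methyl; syn-carbocupration finishes the side chain.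

Key step: step 6

Remark (numbering and assumption): eremophilane numbering is used. Ring A = C1–C2–C3–C4–C5–C10 (ester oxygen on C3, methyls on C4 and C5); ring B = C5–C6–C7–C8–C9–C10 (C7 carries the isopropylidene carbon C11). Carbinol centres that are created only to be destroyed again are not controlled, are expected as epimer mixtures and are left undefined in the SMILES.

Step 1
Reactants: 1 2-methylcyclohexane-1,3-dione; 2 acrolein
Product: 3 3-(1-methyl-2,6-dioxocyclohexyl)propanal
Conditions: H2O, rt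
Reagents that add atoms: none
Why: Michael addition of the acidic cyclic 1,3-dione to acrolein should give the prochiral 2,2-disubstituted dione; C5 becomes quaternary but is not yet stereogenic.

Step 2
Reactants: 3 3-(1-methyl-2,6-dioxocyclohexyl)propanal
Product: 4 (3aS,7aR)-7a-hydroxy-3a-methylhexahydro-1H-indene-1,4(2H)-dione
Conditions: chiral aminoindanol-derived N-pentafluorophenyl triazolium tetrafluoroborate (10 mol%, enantiomer chosen to give 4), Et3N (10 mol%), CH2Cl2, rt
Reagents that add atoms: none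
Why: Desymmetrising intramolecular crossed benzoin reaction: the Breslow intermediate of the aldehyde adds to one of the two enantiotopic ring ketones, so the chiral carbene fixes C5 (3aS) and, through the three-atom tether, the cis-fused C10 carbinol (7aR).

Step 3
Reactants: 4 (3aS,7aR)-7a-hydroxy-3a-methylhexahydro-1H-indene-1,4(2H)-dione
Product: 5 (3aS,7aR)-1-ethenyl-1,7a-dihydroxy-3a-methyloctahydro-4H-inden-4-one (C1 epimers)
Conditions: CH2=CHMgBr (2.2 equiv), THF, −78 °C; aq. NH4Cl
Reagents that add atoms: vinylmagnesium bromide, C=C[Mg]Br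
Why: Grignard addition under chelation control: the first equivalent makes the C10 magnesium alkoxide, whose five-membered chelate activates the neighbouring C8 carbonyl so that it should react before the neopentyl C4 ketone; the configuration of the new C8 carbinol is irrelevant because C8 becomes a ketone again in step 6.

Step 4
Reactants: 5 (3aS,7aR)-1-ethenyl-1,7a-dihydroxy-3a-methyloctahydro-4H-inden-4-one
Product: 6 (3aS,7aR)-1-ethenyl-1,7a-dihydroxy-3a-methyl-2,3,3a,6,7,7a-hexahydro-1H-inden-4-yl trifluoromethanesulfonate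
Conditions: KHMDS (3.2 equiv), THF, −78 °C; N-(5-chloropyridin-2-yl)bis(trifluoromethanesulfonimide) (1.1 equiv); aq. NH4Cl
Reagents that add atoms: N-(5-chloropyridin-2-yl)bis(trifluoromethanesulfonimide), FC(F)(F)S(=O)(=O)N(c1ccc(Cl)cn1)S(=O)(=O)C(F)(F)F
Why: Enol triflate formation: the only remaining ketone can enolise only towards C3 (C5 is quaternary), and the potassium enolate should be O-sulfonylated far faster than the two hindered tertiary alkoxides.

Step 5
Reactants: 6 (3aS,7aR)-1-ethenyl-1,7a-dihydroxy-3a-methyl-2,3,3a,6,7,7a-hexahydro-1H-inden-4-yl trifluoromethanesulfonate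
Product: 8 (3aS,7aR)-1-formyl-1,7a-dihydroxy-3a-methyl-2,3,3a,6,7,7a-hexahydro-1H-inden-4-yl trifluoromethanesulfonate, via ozonide 7 (not isolated)
Conditions: O3, CH2Cl2, −78 °C; Me2S, −78 °C to rt
Reagents that add atoms: ozone, [O-][O+]=O
Why: Ozonolysis with reductive work-up: electrophilic ozone should cleave the monosubstituted vinyl group selectively, because the triflate-bearing C3=C4 double bond is strongly deactivated.

Step 6
Reactants: 8 (3aS,7aR)-1-formyl-1,7a-dihydroxy-3a-methyl-2,3,3a,6,7,7a-hexahydro-1H-inden-4-yl trifluoromethanesulfonate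
Product: 11 (4aS)-1-[(tert-butyldimethylsilyl)oxy]-4a-methyl-2-oxo-2,3,4,4a,7,8-hexahydronaphthalen-5-yl trifluoromethanesulfonate, via ring-expanded ketol 9 (not isolated), via diosphenol 10 (not isolated)
Conditions: DBU (3 equiv), toluene, rt to 60 °C; then TBSCl (1.5 equiv), rt
Reagents that add atoms: tert-butyldimethylsilyl chloride, CC(C)(C)[Si](C)(C)Cl
Why: Deprotonation of the C8 tertiary hydroxyl triggers an α-ketol (acyloin) rearrangement in which the C8–C10 σ-bond migrates to the formyl carbon C9 while C8 becomes the ketone, driven by aldehyde-to-ketone conversion and relief of hydrindane strain; the closest known reaction type is the D-homoannulation of 17-hydroxy-20-oxo steroids and the enlargement of 1-hydroxycycloalkanecarbaldehydes to 2-hydroxycycloalkanones. The six-membered ring C5–C6–C7–C8–C9–C10 is therefore formed from the cyclopentane C5–C6–C7–C8–C10 by a one-carbon ring expansion (1,2-alkyl shift), not by a cyclisation, and ring A is untouched. Enolisation of ketol 9 at C9 and E1cB loss of the C10 hydroxyl then give the C9=C10 enol, that is diosphenol 10 as its DBU salt, which TBSCl traps on O9. No stereocentre is created: C8 and C10 become sp2 and C5, set in step 2, cannot epimerise. The step needs regioselective migration (C10 rather than C7): the fully substituted, oxygen-bearing C10 is the better migrating group, and migration of C7 or a retro-aldol/aldol detour through a C10 ketone should converge on the same product, because enediol tautomerism interchanges the ketone and carbinol carbons before the irreversible β-elimination. The tetrasubstituted C9=C10 enol is the favoured diosphenol tautomer, and the alkenyl triflate is inert to DBU.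

Step 7
Reactants: 11 (4aS)-1-[(tert-butyldimethylsilyl)oxy]-4a-methyl-2-oxo-2,3,4,4a,7,8-hexahydronaphthalen-5-yl trifluoromethanesulfonate
Product: 12 (4aR)-1-[(tert-butyldimethylsilyl)oxy]-4a,5-dimethyl-4,4a,7,8-tetrahydronaphthalen-2(3H)-one
Conditions: MeZnCl (2 equiv), Pd(PPh3)4 (5 mol%), THF, 50 °C
Reagents that add atoms: methylzinc chloride, C[Zn]Cl
Why: Negishi cross-coupling of the alkenyl triflate installs the C4 methyl without any cationic intermediate next to quaternary C5, and the methylzinc reagent should not touch the silyloxy enone.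

Step 8
Reactants: 12 (4aR)-1-[(tert-butyldimethylsilyl)oxy]-4a,5-dimethyl-4,4a,7,8-tetrahydronaphthalen-2(3H)-one
Product: 13 (4aR)-1-[(tert-butyldimethylsilyl)oxy]-3-(2-hydroxypropan-2-yl)-4a,5-dimethyl-4,4a,7,8-tetrahydronaphthalen-2(3H)-one (C3 epimers)
Conditions: LDA (1.1 equiv), THF, −78 °C; acetone; AcOH, −78 °C
Reagents that add atoms: acetone, CC(C)=O
Why: Aldol addition: kinetic deprotonation of the 2-silyloxy enone by LDA occurs at the α' carbon C7 and the lithium enolate adds to acetone; the C7 configuration is lost in step 9.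

Step 9
Reactants: 13 (4aR)-1-[(tert-butyldimethylsilyl)oxy]-3-(2-hydroxypropan-2-yl)-4a,5-dimethyl-4,4a,7,8-tetrahydronaphthalen-2(3H)-one
Product: 15 (4aR)-1-[(tert-butyldimethylsilyl)oxy]-4a,5-dimethyl-3-(propan-2-ylidene)-4,4a,7,8-tetrahydronaphthalen-2(3H)-one, via tertiary mesylate 14 (not isolated)
Conditions: MsCl, Et3N, CH2Cl2, 0 °C; then DBU, rt
Reagents that add atoms: none
Why: Mesylation of the tertiary aldol (sulfene mechanism) followed by E1cB elimination through the C8 enolate should give the conjugated tetrasubstituted C7=C11 alkene, DBU moving any isopropenyl isomer into conjugation.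

Step 10
Reactants: 15 (4aR)-1-[(tert-butyldimethylsilyl)oxy]-4a,5-dimethyl-3-(propan-2-ylidene)-4,4a,7,8-tetrahydronaphthalen-2(3H)-one
Product: 17 (4aR,5R,6R)-1-[(tert-butyldimethylsilyl)oxy]-6-hydroxy-4a,5-dimethyl-3-(propan-2-ylidene)-4,4a,5,6,7,8-hexahydronaphthalen-2(3H)-one, via C3 alkylborane 16 (not isolated)
Conditions: BH3·SMe2 (1.2 equiv), THF, 0 °C; then 30% H2O2, aq. NaOAc, 0 °C to rt
Reagents that add atoms: hydrogen peroxide, OO
Why: Hydroboration–oxidation: in the Δ9(10)-octalone the C5 methyl is axial and shields one face, so syn addition of H–B should occur from the opposite face with boron at the less substituted C3, setting C4 (methyl cis to the C5 methyl) and C3 (hydroxyl trans to the C4 methyl) together; the isolated trisubstituted alkene is expected to react before the hindered cross-conjugated C8 carbonyl.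

Step 11
Reactants: 18 3-bromoprop-1-yne (propargyl bromide); 19 (Z)-2-methylbut-2-enoic acid (angelic acid)
Product: 20 prop-2-yn-1-yl (Z)-2-methylbut-2-enoate
Conditions: K2CO3, DMF, rt
Reagents that add atoms: none
Why: SN2 O-alkylation of potassium angelate needs no activation of the acid, so isomerisation of the angelate to the tiglate is not expected.

Step 12
Reactants: 20 prop-2-yn-1-yl (Z)-2-methylbut-2-enoate
Product: 21 4-{[(Z)-2-methylbut-2-enoyl]oxy}but-2-ynoic acid
Conditions: LiHMDS (1.05 equiv), THF, −78 °C; CO2; aq. HCl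
Reagents that add atoms: carbon dioxide, O=C=O
Why: Carboxylation of the lithium acetylide (deprotonation of the terminal C–H is much faster than any reaction at the hindered enoate) should give the ynoic acid, which cannot lactonise.

Step 13
Reactants: 17 (4aR,5R,6R)-1-[(tert-butyldimethylsilyl)oxy]-6-hydroxy-4a,5-dimethyl-3-(propan-2-ylidene)-4,4a,5,6,7,8-hexahydronaphthalen-2(3H)-one; 21 4-{[(Z)-2-methylbut-2-enoyl]oxy}but-2-ynoic acid
Product: 22 (1R,2R,8aR)-5-[(tert-butyldimethylsilyl)oxy]-1,8a-dimethyl-6-oxo-7-(propan-2-ylidene)-1,2,3,4,6,7,8,8a-octahydronaphthalen-2-yl 4-{[(Z)-2-methylbut-2-enoyl]oxy}but-2-ynoate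
Conditions: DIC, DMAP (10 mol%), CH2Cl2, 0 °C
Reagents that add atoms: none
Why: Steglich esterification of the only free hydroxyl (equatorial C3–OH); the stereocentres are untouched and the enol oxygen is masked as its silyl ether.

Step 14
Reactants: 22 (1R,2R,8aR)-5-[(tert-butyldimethylsilyl)oxy]-1,8a-dimethyl-6-oxo-7-(propan-2-ylidene)-1,2,3,4,6,7,8,8a-octahydronaphthalen-2-yl 4-{[(Z)-2-methylbut-2-enoyl]oxy}but-2-ynoate
Product: 23 (1R,2R,8aR)-5-[(tert-butyldimethylsilyl)oxy]-1,8a-dimethyl-6-oxo-7-(propan-2-ylidene)-1,2,3,4,6,7,8,8a-octahydronaphthalen-2-yl (2Z)-3-methyl-4-{[(2Z)-2-methylbut-2-enoyl]oxy}but-2-enoate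
Conditions: Me2CuLi (1.3 equiv), THF, −78 °C; AcOH, −78 °C
Reagents that add atoms: lithium dimethylcuprate, [Li+].C[Cu-]C
Why: syn-Carbocupration of the ynoate with cold protonation places methyl and hydrogen cis, giving the Z-enoate with CH2O cis to the ester carbonyl; it should be much faster than cuprate addition to the β,β-disubstituted enones or the angelate and than SN2' loss of the poor carboxylate leaving group.

Step 15
Reactants: 23 (1R,2R,8aR)-5-[(tert-butyldimethylsilyl)oxy]-1,8a-dimethyl-6-oxo-7-(propan-2-ylidene)-1,2,3,4,6,7,8,8a-octahydronaphthalen-2-yl (2Z)-3-methyl-4-{[(2Z)-2-methylbut-2-enoyl]oxy}but-2-enoate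
Product: 24 (1R,2R,8aR)-5-hydroxy-1,8a-dimethyl-6-oxo-7-(propan-2-ylidene)-1,2,3,4,6,7,8,8a-octahydronaphthalen-2-yl (2Z)-3-methyl-4-{[(2Z)-2-methylbut-2-enoyl]oxy}but-2-enoate (CNP0228871.1)
Conditions: HF·pyridine, THF, 0 °C
Reagents that add atoms: none
Why: Fluoride-mediated cleavage of the silyl enol ether should liberate the diosphenol under conditions that leave both enoate esters and their Z geometry intact.

Compound list
1 | 2-methylcyclohexane-1,3-dione | CC1C(=O)CCCC1=O | starting material
2 | acrolein | C=CC=O | starting material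
3 | 3-(1-methyl-2,6-dioxocyclohexyl)propanal | CC1(CCC=O)C(=O)CCCC1=O | intermediate
4 | (3aS,7aR)-7a-hydroxy-3a-methylhexahydro-1H-indene-1,4(2H)-dione (cis-fused ketol) | C1CC[C@]2(O)C(=O)CC[C@]2(C)C1=O | intermediate
5 | (3aS,7aR)-1-ethenyl-1,7a-dihydroxy-3a-methyloctahydro-4H-inden-4-one (C1 epimers) | C1CC[C@]2(O)C(O)(C=C)CC[C@]2(C)C1=O | intermediate
6 | (3aS,7aR)-1-ethenyl-1,7a-dihydroxy-3a-methyl-2,3,3a,6,7,7a-hexahydro-1H-inden-4-yl trifluoromethanesulfonate | FC(F)(F)S(=O)(=O)OC1=CCC[C@]2(O)C(O)(C=C)CC[C@]12C | intermediate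
7 | secondary ozonide of 6 (1,2,4-trioxolan-3-yl group on the C8 carbinol) | FC(F)(F)S(=O)(=O)OC1=CCC[C@]2(O)C(O)(C3OOCO3)CC[C@]12C | intermediate
8 | (3aS,7aR)-1-formyl-1,7a-dihydroxy-3a-methyl-2,3,3a,6,7,7a-hexahydro-1H-inden-4-yl trifluoromethanesulfonate | FC(F)(F)S(=O)(=O)OC1=CCC[C@]2(O)C(O)(C=O)CC[C@]12C | intermediate
9 | (4aS,8aR)-1,8a-dihydroxy-4a-methyl-2-oxo-1,2,3,4,4a,7,8,8a-octahydronaphthalen-5-yl trifluoromethanesulfonate (ring-expanded ketol, C1 epimers) | FC(F)(F)S(=O)(=O)OC1=CCC[C@]2(O)C(O)C(=O)CC[C@]12C | intermediate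
10 | (4aS)-1-hydroxy-4a-methyl-2-oxo-2,3,4,4a,7,8-hexahydronaphthalen-5-yl trifluoromethanesulfonate (diosphenol) | FC(F)(F)S(=O)(=O)OC1=CCCC2=C(O)C(=O)CC[C@]12C | intermediate
11 | (4aS)-1-[(tert-butyldimethylsilyl)oxy]-4a-methyl-2-oxo-2,3,4,4a,7,8-hexahydronaphthalen-5-yl trifluoromethanesulfonate | FC(F)(F)S(=O)(=O)OC1=CCCC2=C(O[Si](C)(C)C(C)(C)C)C(=O)CC[C@]12C | intermediate
12 | (4aR)-1-[(tert-butyldimethylsilyl)oxy]-4a,5-dimethyl-4,4a,7,8-tetrahydronaphthalen-2(3H)-one | CC1=CCCC2=C(O[Si](C)(C)C(C)(C)C)C(=O)CC[C@]12C | intermediate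
13 | (4aR)-1-[(tert-butyldimethylsilyl)oxy]-3-(2-hydroxypropan-2-yl)-4a,5-dimethyl-4,4a,7,8-tetrahydronaphthalen-2(3H)-one (C3 epimers) | CC1=CCCC2=C(O[Si](C)(C)C(C)(C)C)C(=O)C(C(C)(C)O)C[C@]12C | intermediate
14 | tertiary methanesulfonate of 13 | CC1=CCCC2=C(O[Si](C)(C)C(C)(C)C)C(=O)C(C(C)(C)OS(C)(=O)=O)C[C@]12C | intermediate
15 | (4aR)-1-[(tert-butyldimethylsilyl)oxy]-4a,5-dimethyl-3-(propan-2-ylidene)-4,4a,7,8-tetrahydronaphthalen-2(3H)-one | CC1=CCCC2=C(O[Si](C)(C)C(C)(C)C)C(=O)C(=C(C)C)C[C@]12C | intermediate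
16 | C3 alkylborane (BH2 in place of the hydroxyl of 17, same configuration) | B[C@@H]1CCC2=C(O[Si](C)(C)C(C)(C)C)C(=O)C(=C(C)C)C[C@]2(C)[C@H]1C | intermediate
17 | (4aR,5R,6R)-1-[(tert-butyldimethylsilyl)oxy]-6-hydroxy-4a,5-dimethyl-3-(propan-2-ylidene)-4,4a,5,6,7,8-hexahydronaphthalen-2(3H)-one | O[C@@H]1CCC2=C(O[Si](C)(C)C(C)(C)C)C(=O)C(=C(C)C)C[C@]2(C)[C@H]1C | intermediate
18 | 3-bromoprop-1-yne (propargyl bromide) | C#CCBr | starting material
19 | (Z)-2-methylbut-2-enoic acid (angelic acid) | C/C=C(/C)C(=O)O | starting material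
20 | prop-2-yn-1-yl (Z)-2-methylbut-2-enoate | C/C=C(/C)C(=O)OCC#C | intermediate
21 | 4-{[(Z)-2-methylbut-2-enoyl]oxy}but-2-ynoic acid | C/C=C(/C)C(=O)OCC#CC(=O)O | intermediate
22 | (1R,2R,8aR)-5-[(tert-butyldimethylsilyl)oxy]-1,8a-dimethyl-6-oxo-7-(propan-2-ylidene)-1,2,3,4,6,7,8,8a-octahydronaphthalen-2-yl 4-{[(Z)-2-methylbut-2-enoyl]oxy}but-2-ynoate | C/C=C(/C)C(=O)OCC#CC(=O)O[C@@H]1CCC2=C(O[Si](C)(C)C(C)(C)C)C(=O)C(=C(C)C)C[C@]2(C)[C@H]1C | intermediate
23 | (1R,2R,8aR)-5-[(tert-butyldimethylsilyl)oxy]-1,8a-dimethyl-6-oxo-7-(propan-2-ylidene)-1,2,3,4,6,7,8,8a-octahydronaphthalen-2-yl (2Z)-3-methyl-4-{[(2Z)-2-methylbut-2-enoyl]oxy}but-2-enoate | C/C=C(/C)C(=O)OC/C(C)=C\C(=O)O[C@@H]1CCC2=C(O[Si](C)(C)C(C)(C)C)C(=O)C(=C(C)C)C[C@]2(C)[C@H]1C | intermediate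
24 | (1R,2R,8aR)-5-hydroxy-1,8a-dimethyl-6-oxo-7-(propan-2-ylidene)-1,2,3,4,6,7,8,8a-octahydronaphthalen-2-yl (2Z)-3-methyl-4-{[(2Z)-2-methylbut-2-enoyl]oxy}but-2-enoate | C/C=C(/C)C(=O)OC/C(C)=C\C(=O)O[C@@H]1CCC2=C(O)C(=O)C(=C(C)C)C[C@]2(C)[C@H]1C | target

Total step count: 15. Longest linear sequence: 13 (steps 1–10 and 13–15; steps 11–12 make the side-chain acid).

Steps most likely to fail

1. Step 6 (key step). The β-oxido aldehyde may open by retro-aldol faster than the 1,2-shift and feed intermolecular aldol chemistry, or the cascade may stall before the C10 hydroxyl is lost (incomplete β-elimination). The fallback separates the ring expansion from the formation of the C9=C10 bond and replaces the E1cB step by a reductive C–O cleavage. It sets out from 8: a Lewis-acid-mediated α-ketol rearrangement (Al(Ot-Bu)3, toluene) gives the ring-expanded ketol 9, now isolated. DMP oxidation of its secondary C9 hydroxyl gives the 8,9-diketone (4aS,8aR)-8a-hydroxy-4a-methyl-1,2-dioxo-1,2,3,4,4a,7,8,8a-octahydronaphthalen-5-yl trifluoromethanesulfonate F1, in which the C10 hydroxyl is α to a carbonyl. SmI2 (THF/MeOH, −78 °C) then cleaves that C10–O bond reductively to give diosphenol 10. Silylation (TBSCl, imidazole) brings the material back to the route at 11.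

2. Step 3. Chemoselectivity may be lost through competing addition to, or enolisation of, the C4 ketone. The fallback masks C4 and sets out from 4. Selective ketalisation (ethylene glycol, PPTS, benzene, Dean–Stark; the α-hydroxy cyclopentanone carbonyl C8 resists ketalisation) gives the C4 dioxolane (3a'S,7a'R)-7a'-hydroxy-3a'-methylhexahydrospiro[1,3-dioxolane-2,4'-inden]-1'(2'H)-one F2. Vinylmagnesium bromide then adds to the only ketone left and gives the vinyl carbinol ketal (3a'S,7a'R)-1'-ethenyl-3a'-methyloctahydrospiro[1,3-dioxolane-2,4'-indene]-1',7a'-diol F3. Mild deketalisation (PPTS, acetone/H2O) returns to the route at 5.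

3. Step 10. Borane may reduce the C8 carbonyl in competition with hydroboration of the C3=C4 alkene. The fallback accepts the over-reduction and sets out from 15. Excess BH3·THF followed by buffered peroxide gives the diol (4aR,5R,6R)-1-[(tert-butyldimethylsilyl)oxy]-4a,5-dimethyl-3-(propan-2-ylidene)-2,3,4,4a,5,6,7,8-octahydronaphthalene-2,6-diol F4 (C2 epimers), with the C3/C4 centres still set anti to the axial C5 methyl. MnO2 (CH2Cl2, rt) re-oxidises only the doubly allylic C8 alcohol and returns to the route at 17.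

Further compounds
F1 | step 6 | (4aS,8aR)-8a-hydroxy-4a-methyl-1,2-dioxo-1,2,3,4,4a,7,8,8a-octahydronaphthalen-5-yl trifluoromethanesulfonate | FC(F)(F)S(=O)(=O)OC1=CCC[C@]2(O)C(=O)C(=O)CC[C@]12C
F2 | step 3 | (3a'S,7a'R)-7a'-hydroxy-3a'-methylhexahydrospiro[1,3-dioxolane-2,4'-inden]-1'(2'H)-one | C1CC[C@]2(O)C(=O)CC[C@]2(C)C13OCCO3
F3 | step 3 | (3a'S,7a'R)-1'-ethenyl-3a'-methyloctahydrospiro[1,3-dioxolane-2,4'-indene]-1',7a'-diol (C1' epimers) | C1CC[C@]2(O)C(O)(C=C)CC[C@]2(C)C13OCCO3
F4 | step 10 | (4aR,5R,6R)-1-[(tert-butyldimethylsilyl)oxy]-4a,5-dimethyl-3-(propan-2-ylidene)-2,3,4,4a,5,6,7,8-octahydronaphthalene-2,6-diol (C2 epimers) | O[C@@H]1CCC2=C(O[Si](C)(C)C(C)(C)C)C(O)C(=C(C)C)C[C@]2(C)[C@H]1C
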